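4 questions stand on one flask: how much complex with one exchanged it holds at the time of looking, how much after dusk and after noon, and which remedy gains most.

| setting | south | flask |
|---|---|---|
| starting complex | 1.1 M | 1.1 M |
| incoming ligand | 1 equiv | 1.00 equiv |
| leaving ligand | 2 equiv | 2.00 equiv |
| temperature | 25 °C | 25 °C |
| remark | the very flask that is asked about, followed so far |  |
| time |  | 3.0 min |

- south (time / s: complex with one exchanged / %): 20.0: 25.1; 40.0: 19.1; 50.0: 18.8; 80.0: 16.9; 90.0: 16.9; 120: 16.5

(readings scatter by 0.5 percentage points)

- the volume of additions can be left aside
- the numbers in the tables scatter by 0.5 percentage points (one standard deviation)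

- dusk: at 3.0 min raise the temperature by 25 K, then wait 6.0 min
- winter: change nothing and wait 6.0 min more
- noon: at 3.0 min add incoming ligand, 50.0% of the amount charged, then wait 6.0 min
- midnight: at 3.0 min take out 90% of the leaving ligand then present, then wait 6.0 min

- complex with one exchanged, in percent of the starting complex first charged, at 3.0 min
- the remedy with the largest gain of complex with one exchanged, or "none" below 2 percentage points (dusk / winter / noon / midnight / none)
- complex with one exchanged present, in percent of the starting complex first charged, after dusk
- complex with one exchanged present, in percent of the starting complex first charged, after noon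

The south readings look contradictory. Complex with one exchanged stands at 25.1% after 20.0 s, then falls to 16.5% by 120 s. Yet if it were the sole product, the balance of the incoming ligand would leave 74.9% of that ligand at the first reading. A single exchange started from this charge climbs to its end and stays there, so I test it. I write the balance on the incoming ligand: the first exchange takes one incoming ligand and one starting complex and gives one leaving ligand. With the readings as the amount exchanged, I reckon

Q = [complex with one exchanged][leaving ligand] / ([starting complex][incoming ligand])

at 20.0 s: Q = 1.01

at 120 s: Q = 0.512

I carry the second value as the one-step quotient, the reaction quotient of the first exchange with the balance written as if no other product existed. It drops to about half of the first value, so that balance is incomplete: material stands in forms these readings do not show. Q is therefore a reading, an apparent figure. Still, the last readings are flat within their scatter, so I take 16.5% for 3.0 min and expect nothing from winter. Solving Q with the noon charge gives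

after noon: 22.7%

Q holds no temperature, so it says nothing on dusk.

The forecast gives 16.5% now, 17% after dusk and 19% after noon, below my figure, names midnight as best, and says “Heating has no enthalpy data, so I expect little change.”

The flask gives 15.9% now, 39.1% after dusk and 18.5% after noon. Dusk gains most, 23 percentage points, against 3.5 points for midnight, 2.6 points for noon and −0.029 points for winter.

    starting complex + incoming ligand ⇌ leaving ligand + complex with one exchanged (K = 4.90, k = 0.130 M⁻¹ s⁻¹, Ea = 57.0 kJ mol⁻¹, ΔH = 34.0 kJ mol⁻¹)
    complex with one exchanged + incoming ligand ⇌ leaving ligand + complex with two exchanged (K = 2.70, k = 0.0760 M⁻¹ s⁻¹, Ea = 67.0 kJ mol⁻¹, ΔH = −26.0 kJ mol⁻¹)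
    complex with two exchanged + incoming ligand ⇌ leaving ligand + complex with three exchanged (K = 0.760, k = 0.200 M⁻¹ s⁻¹, Ea = 59.0 kJ mol⁻¹, ΔH = −65.0 kJ mol⁻¹)
    starting complex ⇌ dormant form (K = 4.30, k = 0.0580 s⁻¹, Ea = 77.0 kJ mol⁻¹, ΔH = −20.0 kJ mol⁻¹)
    (constants at 25 °C)

On this flask, my noon figure from Q of 0.512 stands 4.2 points above the computed one. Q does write the first exchange as running back, and that reverse step is the main reason the flask stands so low: the run without it holds 68.3% at 3.0 min against 15.9%. On the neighbour flask with 0.250 equiv of incoming ligand, the same Q gives 4.81%, and the computed flask holds 6.42%.

The readings stem from a simulated flask for substances that don't exist.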